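The pitfall raised at this meeting was reading a quick conversion of starting material as a good yield of target.

    starting material + reagent → intermediate + released group (k1 = 0.011 L mol⁻¹ min⁻¹, Ea1 = 87.0 kJ mol⁻¹)
    intermediate ⇌ target (K2 = 2.4, k2 = 0.0059 min⁻¹, Ea2 = 121 kJ mol⁻¹, ΔH2 = −13.0 kJ mol⁻¹)
    intermediate ⇌ isomer of the product (K3 = 280, k3 = 0.0027 min⁻¹, Ea3 = 117 kJ mol⁻¹, ΔH3 = 54.0 kJ mol⁻¹)
    crystals ⇌ released group, rate k4*(cs4 - [released group]) while solid is left; crystals form when [released group] > cs4 (cs4 = 0.065 M, k4 = 0.16 min⁻¹)
    (constants at 90 °C)

all flasks: starting material 0.64 M; reagent 1.00 equiv; time 30 h
- teal: temperature 90 °C
- blue: at 60 °C until 10 h, from then on at 120 °C
- violet: temperature 60 °C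
- grey: temperature 120 °C

1. the best flask by amount of target, in percent of the starting material charged; "all alike" if 1.5 percentage points covers them all (teal / blue / violet / grey / all alike)
2. amount of target at the end, in percent of the starting material charged, teal
3. amount of target at the end, in percent of the starting material charged, blue
4. amount of target at the end, in percent of the starting material charged, violet
5. amount of target at the end, in percent of the starting material charged, grey

- what is said of released group includes crystals
- crystals is a solid; its amount is given per volume of the solution
- all constants are for 90 °C and move with temperature by the activation energies and enthalpies

One member favoured grey, at 120 °C, for its speed. I answered that we should first ask where the flask is heading, and only then how fast, since the target is no dead end: it can return to intermediate, and intermediate also passes to the isomer of the product.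

I then reckoned the end state by hand. Let K_P be the equilibrium constant from intermediate to target, and K_Q the one from intermediate to isomer. For grey they are 1.73 and 1100, and K_P divided by the sum of one, K_P and K_Q gives 0.157%. I called this φ, the floor share: the fraction of the material in those three forms that stands as target once both equilibria hold. It is the end point of thermodynamic control, as against the kinetic control that holds earlier.

A second member asked whether grey gets there within 30 h. I could say this much: by the step between them alone, both ways together, target and intermediate relax with a half-life of 0.0583 h in grey, short against 30 h. Heating also raises the rate constant of the step to isomer faster than that of the first step, because the activation energy of the step to isomer stands 30.0 kJ mol⁻¹ above that of the first step. How fast the material reaches the isomer I did not finish by hand, so what follows was a commitment and not a proof. I committed to grey ending near φ, and to blue ending near the same figure, since blue spends its last 20.0 h at the same temperature. Teal and violet I could not rank this way.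

The forecast went further. It named teal as best, with 21.5% for teal (range 19.5% to 23.5%), 7.8% for violet, 0.19% for blue and 0.17% for grey. Its ground was that 120 °C “collapses it to the roughly 0.16% equilibrium level plus a small contribution from the remaining feed”. On grey the two of us differ slightly: my figure stops at φ, 0.157%, while the forecast's stands at 0.17%.

The simulation gives teal as best, at 21.5%, with violet at 7.09%, blue at 0.195% and grey at 0.173%. Grey still holds 0.87% of its starting material at 30.0 h, and its target stands 0.016 percentage points above φ. Blue has the same φ over its last hours; it keeps 1.3% of its starting material at 30.0 h, its target stands 0.038 points above φ, and left until 300 h, blue reads 0.157% of target.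

The constants used here stand for no real mixture; no experiment stands behind them.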